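## Retrosynthetic overview
1. C2–aryl bond, made last: a chroman-2-yl oxocarbenium ion (from a C2 formate) is captured by 2,4-diformylphloroglucinol, and C2 settles trans to C3.
2. The C2 formate comes from Baeyer–Villiger excision of a temporary formyl handle on C2.
3. Key disconnection, C2–C3: an enantioselective 6-exo enaminyl-radical cyclisation of an aryloxyacetaldehyde onto a C-prenyl group. The prenyl group is the latent isopropyl group. This step closes the pyran ring and fixes C3.
4. The cyclisation substrate comes from phlorisovalerophenone by C-prenylation and then 4-O-(2-oxoethyl) ether formation.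
5. Ring order: both benzene rings derive from phloroglucinol (made from resorcinol by C–H borylation/oxidation). The pyran ring is the only ring built, and it is built in the radical step.

Assumption: the sense of induction of the imidazolidinone in the key cyclisation is assigned by analogy with its other enamine-radical reactions. If it proves opposite, the equally available enantiomeric catalyst is used.

## Route

Step 1
Reactants: 1 resorcinol (benzene-1,3-diol)
Product: 3 phloroglucinol (benzene-1,3,5-triol), via tris-boryl arene 2 (not isolated)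
Conditions: HBpin (4 equiv), [Ir(OMe)(cod)]2 (1.5 mol %), dtbpy (3 mol %), THF, 80 °C; then 30% aq H2O2, 0 °C → rt
Reagents that add atoms: pinacolborane CC1(C)OBOC1(C)C (B in 2); hydrogen peroxide OO
Why: The two OH groups are masked in situ as O–Bpin, the sterically governed Ir-catalysed C–H borylation reaches only C5 (the one C–H without an ortho substituent), and oxidation/hydrolysis gives the triol (C–H borylation/oxidation).

Step 2
Reactants: 3 phloroglucinol; 4 isovaleryl chloride (3-methylbutanoyl chloride)
Product: 5 phlorisovalerophenone, 1-(2,4,6-trihydroxyphenyl)-3-methylbutan-1-one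
Conditions: MeSO3H (solvent), 70 °C
Reagents that add atoms: none
Why: Friedel–Crafts C-acylation (O-acylation/Fries in strong acid) stops after one acyl group because the chelated ketone deactivates the ring.

Step 3
Reactants: 5 phlorisovalerophenone; 6 prenyl bromide (1-bromo-3-methylbut-2-ene)
Product: 7 3-methyl-1-[2,4,6-trihydroxy-3-(3-methylbut-2-enyl)phenyl]butan-1-one
Conditions: KOH (1 equiv), H2O, 0 °C → rt, 6 (0.9 equiv)
Reagents that add atoms: none
Why: In protic medium the phloroglucinolate reacts as a vinylogous enolate and is C-alkylated by the soft allylic bromide (C-prenylation), and the two free ring carbons are equivalent, so only one mono-prenyl isomer can form.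

Step 4
Reactants: 7 C-prenyl phlorisovalerophenone; 8 2,2-dimethoxyethanol
Product: 10 2-[3,5-dihydroxy-4-(3-methylbutanoyl)-2-(3-methylbut-2-enyl)phenoxy]acetaldehyde, via dimethyl acetal 9 (not isolated)
Conditions: PPh3, DIAD, THF, 0 °C → rt; then 2 M HCl, THF, 40 °C
Reagents that add atoms: water O
Why: Mitsunobu etherification selects the most acidic, non-chelated OH para to the ketone (the two ortho OH groups are hydrogen-bonded to C=O), and mild acetal hydrolysis then frees the aldehyde.

Step 5
Reactants: 10 aryloxyacetaldehyde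
Product: 11 (2R,3S)-5,7-dihydroxy-6-(3-methylbutanoyl)-3-(propan-2-yl)-3,4-dihydro-2H-chromene-2-carbaldehyde (2,3-trans)
Conditions: (2R,5S)-2-tert-butyl-3,5-dimethylimidazolidin-4-one·TFA (20 mol %), [Ir(Fmppy)2(dtbbpy)]PF6 (1 mol %), 2,4,6-triisopropylbenzenethiol (10 mol %), DME, blue LEDs, 0 °C
Reagents that add atoms: none
Why: Proposed new method: the chiral enamine of 10 is oxidised by the excited Ir catalyst to an electrophilic enaminyl radical cation whose unshielded face adds 6-exo-trig, through a chair transition state, to the less substituted carbon of the nucleophilic prenyl olefin (forming C2–C3 and setting C2 and C3 trans in one event), the resulting tertiary radical takes H from the thiol to reveal the isopropyl group, and hydrolysis releases the amine; the closest known reaction type is the enamine/photoredox/HAT triple-catalytic intramolecular α-alkylation of aldehydes with trisubstituted olefins (SOMO-type radical cyclisation), and what is new here is the α-aryloxy aldehyde and the free acylphloroglucinol.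

Step 6
Reactants: 3 phloroglucinol
Product: 13 2,4-diformylphloroglucinol (2,4,6-trihydroxybenzene-1,3-dicarbaldehyde), via bis-iminium salt 12 (not isolated)
Conditions: POCl3 (2.5 equiv), DMF (2.5 equiv), dioxane, rt; then H2O
Reagents that add atoms: N,N-dimethylformamide CN(C)C=O; water O
Why: Double Vilsmeier–Haack formylation stops at two because the two iminium groups deactivate the last ring position until work-up.

Step 7
Reactants: 11 chroman-2-carbaldehyde; 13 2,4-diformylphloroglucinol
Product: 15 5-[(2R,3S)-5,7-dihydroxy-6-(3-methylbutanoyl)-3-(propan-2-yl)-3,4-dihydro-2H-chromen-2-yl]-2,4,6-trihydroxybenzene-1,3-dicarbaldehyde (target), via chromanyl formate 14 (not isolated)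
Conditions: mCPBA (1.05 equiv), CH2Cl2, 0 °C; NaHCO3 wash, solvent swap; then 13 (3 equiv), BF3·OEt2 (0.3 equiv), MeCN, −30 °C → rt, slow addition of 14
Reagents that add atoms: 3-chloroperbenzoic acid OOC(=O)c1cccc(Cl)c1 (O in 14)
Why: Baeyer–Villiger oxidation with retentive migration of the α-oxygenated C2 turns the formyl handle into a formate leaving group, Lewis-acid ionisation gives the oxocarbenium ion, which is attacked by the only free carbon of 13 anti to the C3 isopropyl group (Friedel–Crafts C-arylation of the aryl C-glycosylation type), and reversible ring opening through the ortho-quinone methide funnels C2 to the diequatorial trans (2R) isomer while C3 is untouched.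

## Compound list
1 | resorcinol | Oc1cccc(O)c1 | starting material
2 | 2,2'-{[5-(4,4,5,5-tetramethyl-1,3,2-dioxaborolan-2-yl)-1,3-phenylene]bis(oxy)}bis(4,4,5,5-tetramethyl-1,3,2-dioxaborolane) | CC1(C)OB(Oc2cc(OB3OC(C)(C)C(C)(C)O3)cc(B4OC(C)(C)C(C)(C)O4)c2)OC1(C)C | intermediate
3 | phloroglucinol | Oc1cc(O)cc(O)c1 | intermediate
4 | isovaleryl chloride | CC(C)CC(=O)Cl | starting material
5 | phlorisovalerophenone | CC(C)CC(=O)c1c(O)cc(O)cc1O | intermediate
6 | prenyl bromide | CC(C)=CCBr | starting material
7 | 3-methyl-1-[2,4,6-trihydroxy-3-(3-methylbut-2-enyl)phenyl]butan-1-one | CC(C)CC(=O)c1c(O)cc(O)c(CC=C(C)C)c1O | intermediate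
8 | 2,2-dimethoxyethanol | COC(CO)OC | starting material
9 | 1-[4-(2,2-dimethoxyethoxy)-2,6-dihydroxy-3-(3-methylbut-2-enyl)phenyl]-3-methylbutan-1-one | CC(C)CC(=O)c1c(O)cc(OCC(OC)OC)c(CC=C(C)C)c1O | intermediate
10 | 2-[3,5-dihydroxy-4-(3-methylbutanoyl)-2-(3-methylbut-2-enyl)phenoxy]acetaldehyde | CC(C)CC(=O)c1c(O)cc(OCC=O)c(CC=C(C)C)c1O | intermediate
11 | (2R,3S)-5,7-dihydroxy-6-(3-methylbutanoyl)-3-(propan-2-yl)chromane-2-carbaldehyde | CC(C)CC(=O)c1c(O)cc2c(c1O)C[C@@H](C(C)C)[C@H](C=O)O2 | intermediate
12 | N,N'-[(2,4,6-trihydroxy-1,3-phenylene)dimethylidyne]bis(N-methylmethanaminium) dichloride | C[N+](C)=Cc1c(O)cc(O)c(C=[N+](C)C)c1O.[Cl-].[Cl-] | intermediate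
13 | 2,4,6-trihydroxybenzene-1,3-dicarbaldehyde | O=Cc1c(O)cc(O)c(C=O)c1O | intermediate
14 | (2S,3S)-5,7-dihydroxy-6-(3-methylbutanoyl)-3-(propan-2-yl)chroman-2-yl formate | CC(C)CC(=O)c1c(O)cc2c(c1O)C[C@@H](C(C)C)[C@H](OC=O)O2 | intermediate
15 | target, (2R,3S), 2,3-trans | CC(C)CC(=O)c1c(O)cc2c(c1O)C[C@@H](C(C)C)[C@H](c1c(O)c(C=O)c(O)c(C=O)c1O)O2 | target

## Totals
- Total steps: 7
- Longest linear sequence: 6 (steps 1, 2, 3, 4, 5, 7)

## Steps most likely to fail

**Step 5.**
- Risks:
  - The α-aryloxy enaminyl radical cation is less electrophilic than the alkyl cases.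
  - The iminium of 10 can be attacked by the nucleophilic ring C–H ortho to the ether, giving a benzofuran.
  - The free phenols may quench radicals.
- Fallback: it sets out from 5 and comes back at 15.
  - 5 is aminomethylated with dimethylmethyleneammonium iodide to the Mannich base 1-[3-(dimethylaminomethyl)-2,4,6-trihydroxyphenyl]-3-methylbutan-1-one F1.
  - On gentle warming this loses dimethylamine to the ortho-quinone methide 3,5-dihydroxy-4-(3-methylbutanoyl)-6-methylidenecyclohexa-2,4-dien-1-one F2.
  - F2 is trapped in situ by the enamine formed from isovaleraldehyde and a diphenylprolinol silyl ether (enantiomer chosen for 3S). This polar organocatalytic Michael addition/hemiacetalisation gives the lactol 1-[(3S)-2,5,7-trihydroxy-3-(propan-2-yl)-3,4-dihydro-2H-chromen-6-yl]-3-methylbutan-1-one F3.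
  - The lactol is ionised with BF3·OEt2 in the presence of 13 to give 15.

**Step 7.**
- Risks:
  - 13 is a weak carbon nucleophile, so the oxocarbenium ion may be attacked instead by the free ring C–H of a second chroman molecule.
  - The ion may also lose H-3 to the 4H-chromene, which would erode the ee.
- Fallback: it sets out from 14 and comes back at 15.
  - 14 is solvolysed in NaOAc/AcOH–H2O to the open hydroxy-aldehyde (2S)-3-methyl-2-{[2,4,6-trihydroxy-3-(3-methylbutanoyl)phenyl]methyl}butanal F4.
  - At 50–60 °C F4 undergoes Knoevenagel condensation with the acidic ring C–H of 13. The product is the ortho-quinone methide 2,4-dihydroxy-6-oxo-5-[(2S)-3-methyl-2-{[2,4,6-trihydroxy-3-(3-methylbutanoyl)phenyl]methyl}butylidene]cyclohexa-1,3-diene-1,3-dicarbaldehyde F5.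
  - Fast intramolecular oxa-Michael addition of the phenol para to the ketone closes the pyran ring to trans 15. No oxocarbenium ion is involved.

**Step 4.**
- Risks:
  - Acid hydrolysis of the electron-poor acetal may be slower than acid-induced cyclisation of the prenyl phenol to a dimethylchroman.
  - It may also be slower than benzofuran formation from the liberated aldehyde.
- Fallback: it sets out from 7 and comes back at 10.
  - Mitsunobu etherification with excess ethylene glycol gives the alcohol 1-[2,6-dihydroxy-4-(2-hydroxyethoxy)-3-(3-methylbut-2-enyl)phenyl]-3-methylbutan-1-one F6.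
  - F6 is oxidised under non-acidic Parikh–Doering conditions (SO3·pyridine, DMSO, Et3N) to 10.

Further compounds
F1 | step 5 | 1-[3-(dimethylaminomethyl)-2,4,6-trihydroxyphenyl]-3-methylbutan-1-one | CC(C)CC(=O)c1c(O)cc(O)c(CN(C)C)c1O
F2 | step 5 | 3,5-dihydroxy-4-(3-methylbutanoyl)-6-methylidenecyclohexa-2,4-dien-1-one | C=C1C(=O)C=C(O)C(C(=O)CC(C)C)=C1O
F3 | step 5 | 1-[(3S)-2,5,7-trihydroxy-3-(propan-2-yl)-3,4-dihydro-2H-chromen-6-yl]-3-methylbutan-1-one | CC(C)CC(=O)c1c(O)cc2c(c1O)C[C@@H](C(C)C)C(O)O2
F4 | step 7 | (2S)-3-methyl-2-{[2,4,6-trihydroxy-3-(3-methylbutanoyl)phenyl]methyl}butanal | CC(C)CC(=O)c1c(O)cc(O)c(C[C@@H](C(C)C)C=O)c1O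
F5 | step 7 | 2,4-dihydroxy-6-oxo-5-[(2S)-3-methyl-2-{[2,4,6-trihydroxy-3-(3-methylbutanoyl)phenyl]methyl}butylidene]cyclohexa-1,3-diene-1,3-dicarbaldehyde | CC(C)CC(=O)c1c(O)cc(O)c(C[C@@H](C(C)C)C=C2C(=O)C(C=O)=C(O)C(C=O)=C2O)c1O
F6 | step 4 | 1-[2,6-dihydroxy-4-(2-hydroxyethoxy)-3-(3-methylbut-2-enyl)phenyl]-3-methylbutan-1-one | CC(C)CC(=O)c1c(O)cc(OCCO)c(CC=C(C)C)c1O
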